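A J that needs a Z the flask does not hold cannot be made, so I began with what the charges allow, supposing that each J takes one Z.

| setting | north-west | south-west | alpha | zeta | delta | theta | eta | gamma |
|---|---|---|---|---|---|---|---|---|
| L | 18 mM | 61 mM | 36 mM | 80 mM | 80 mM | 36 mM | 80 mM | 36 mM |
| Z | 43.2 mM | 43.2 mM | 43.2 mM | 43.2 mM | 43.2 mM | 43.2 mM | 43.2 mM | 43.2 mM |
| temperature | 15 °C | 42 °C | 65 °C | 65 °C | 35 °C | 35 °C | 20 °C | 20 °C |
| remark | run made earlier | run made earlier |  |  |  |  |  |  |
| time |  |  | 2.0 h | 2.0 h | 2.0 h | 2.0 h | 2.0 h | 2.0 h |

north-west run (percent of the L charged)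

| time / h | J / % | L / % |
|---|---|---|
| 0.417 | 1.1 | 98.1 |
| 1.33 | 3.9 | 92.0 |
| 2.50 | 8.6 | 85.5 |
| 4.00 | 13.8 | 76.2 |
| 5.00 | 17.9 | 70.4 |

south-west run (percent of the L charged)

| time / min | J / % | L / % |
|---|---|---|
| 10.0 | 3.2 | 85.3 |
| 30.0 | 14.0 | 63.2 |
| 60.0 | 30.5 | 43.4 |
| 80.0 | 40.7 | 35.4 |
| 120 | 52.5 | 27.3 |

(scatter of a reading: 0.5 percentage points)

- ranking by amount of J, in percent of the L charged, from high to low, at 2.0 h (alpha / zeta / delta / theta / eta / gamma)
- the amount of J, in percent of the L charged of the flask you put first, at 2.0 h
- the amount of J, in percent of the L charged of the flask you put last, at 2.0 h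

I tested that supposition on the south-west run, using two different columns. Read as first order, its L fell with a constant of 0.900 h⁻¹ between the first two readings, but with 0.390 h⁻¹ between the last two. Counting one Z per J from the J column, the Z left in the south-west run went over the same spans from 87.9% to 34.2% of its charge. The two ratios, 0.433 for the constant and 0.389 for Z, stood close, but I could not take that as an order in Z: over the first span L lost 22 percentage points while J gained 11 points, so the constant of L was not a constant of J. One Z per J stayed a supposition, and I used it only for what the charges allow.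

I then reckoned zeta at 2.0 h in two ways. The first held the early constant 0.900 h⁻¹ unchanged, without crediting the hotter bath, and so had 83.5% of the L reacted. The second used the charges: the Z charged divided by the L charged was 54.0%, and I called this fraction of the L charged the Z ceiling, the share that a limiting reagent allows. The two ways parted, and I judged that the first one cheats, since its constant had already sunk in the south-west run. For alpha the same fraction was 120%, above the whole charge, so there the ceiling lay above the figure of the first way. I expected zeta just under its ceiling.

The forecast gave alpha > zeta > theta > delta > gamma > eta, with 90% first and 10% last, and it rested on “Z being consumed about 1:1 with J”.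

    L + Z → J + G (k = 7.50 × 10⁻⁴ L mol⁻¹ s⁻¹, Ea = 54.0 kJ mol⁻¹)
    L + Z + G → J + 2 G (k = 0.250 L² mol⁻² s⁻¹, Ea = 43.0 kJ mol⁻¹)
    L ⇌ E (K = 0.670, k = 1.00 × 10⁻⁴ s⁻¹, Ea = 93.0 kJ mol⁻¹, ΔH = −17.0 kJ mol⁻¹)
    (constants at 35 °C)

The flask gave alpha > zeta > delta > theta > eta > gamma, with alpha at 92.6% and gamma at 11.8%; the forecast had delta and theta, and eta and gamma, the other way round. Zeta reached 54.0%, level with its Z ceiling, with 0.00680% of its Z unspent and 33.5% of its L unreacted. The neighbour of alpha with 90 mM of L had a ceiling of 48.0% and held 48.0% of J. The neighbour with 140 mM of L had a ceiling of 30.9% and held 30.9%.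

Readings and results come from a simulation from invented constants, and the scatter is random.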